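The numbers in the tables are simulated from invented constants, and the scatter is random.

The eta run is the nearest neighbour to your cedar flask, and you can get a quick number from it without any mechanism. It was last read at 8.00 h with 75.6% of the electrophile left, so take that reading as the large part and the remaining hours as a correction.

| setting | epsilon | alpha | eta | larch | oak | cedar |
|---|---|---|---|---|---|---|
| electrophile | 0.020 M | 0.020 M | 0.020 M | 0.020 M | 0.020 M | 0.020 M |
| protonated nucleophile | 1 equiv | 2.5 equiv | 4.9 equiv | 1.20 equiv | 2.40 equiv | 4.80 equiv |
| solid base | 0.30 equiv | 0.30 equiv | 0.30 equiv | 0.300 equiv | 0.300 equiv | 0.300 equiv |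
| remark | run made earlier | run made earlier | run made earlier |  |  |  |
| time |  |  |  | 15 h | 15 h | 15 h |

- epsilon (time / h: electrophile / %, target / %): 1.50: 95.2, 4.6; 3.00: 89.7, 10.5; 5.00: 85.1, 14.0; 6.00: 83.8, 15.0; 8.00: 81.7, 15.8
- alpha (time / h: electrophile / %, target / %): 1.50: 94.9, 5.5; 3.00: 88.1, 10.6; 5.00: 83.1, 14.2; 6.00: 82.3, 15.3; 8.00: 78.1, 17.9
- eta (time / h: electrophile / %, target / %): 0.667: 98.1, 1.2; 1.00: 95.9, 3.1; 2.00: 91.7, 7.5; 4.00: 83.5, 14.0; 8.00: 75.6, 19.8

(each reading ± 0.5 percentage points)

- solid, in amounts per volume of the solution: solid base
- at the start none of the solid base is in solution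

* part of the electrophile that has reacted at the end, larch
* part of the electrophile that has reacted at the end, oak
* part of the electrophile that has reacted at the end, cedar
* what raising the equivalents of protonated nucleophile from its lowest to its highest value here does to the part of the electrophile that has reacted (changes below 5 percentage points count as none) (no change / it falls / it rises)

So compute just the correction. Between its last two readings, eta fell from 83.5% to 75.6%, a fractional loss of 0.0248 h⁻¹, and that is a reading with their scatter in it. Call this the tail constant, the late fractional loss of electrophile per hour. I assume the tail stays pseudo-first-order. Carried over the 7.00 h after the last reading, it puts cedar at 36.5% reacted. For larch, the last two epsilon readings give 0.0127 h⁻¹ and 25.2%. For oak, alpha from 5.00 h to 8.00 h gives 0.0207 h⁻¹ and 32.4%. Each comes from the nearest run, with no adjustment for the difference in loading. My answer is therefore that conversion rises, by 11 percentage points, which is larger than the 5 points that counts as a change.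

Your forecast reads 23.5%, 26% and 29% for larch, oak and cedar and says it rises, holding that “More protonated nucleophile seems to raise the apparent ceiling”, and for cedar it stands 7.5 points below my figure.

Larch, oak and cedar give 25.2%, 30.7% and 37.8%, and the trend comes out as it rises, by 13 points. My cedar figure was 1.3 points low and my oak figure 1.7 points high.

    solid base ⇌ free base, rate k1*(cs1 - [free base]) while solid is left; crystals form when [free base] > cs1 (solubility = 16.0 mM, k = 5.10 × 10⁻⁵ s⁻¹)
    acid set free + free base ⇌ salt of the base, settled at all times (K = 2.80 × 10⁵ M⁻¹)
    electrophile + acid set free → side product (k = 0.00340 M⁻¹ s⁻¹)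
    nucleophile + acid set free ⇌ protonated nucleophile, settled at all times (K = 1.20 × 10⁵ M⁻¹)
    electrophile + nucleophile → acid set free + target (k = 0.00520 M⁻¹ s⁻¹)

In cedar itself, the electrophile goes from 76.2% at 7.50 h to 62.2% at 15.0 h, a tail constant of 0.0271 h⁻¹. Now read cedar later, at 2.5 d, with all amounts held. The 0.0248 h⁻¹ read from eta, run on from eta's last reading, gives 79.2% reacted, and that neighbouring flask gives 82.0%, with 18.0% of the electrophile left. In that flask the side product, at 43.0%, stands above the target, at 39.0%.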